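The lactone is traced back to an open-chain (R)-carbinol that carries a propargyl ether and an oxirane. Everything rests on joining the ring carbon that bears the exocyclic methylene (C3) to the ring carbon that bears the carboxyl group (C4) by a Cp2TiCl-mediated (trivalent titanium) epoxide-opening radical 5-exo-dig cyclization. In one operation this closes the five-membered oxygen ring, turns the alkyne into the 1,1-disubstituted alkene at C3, leaves the future carboxyl carbon as CH2OH on C4 and sets C4 trans to the C5 chain. The step exploits the C3 methylene and the oxidised one-carbon substituent at C4 of the oxolanone ring. Chromium oxidations then raise CH2OH to CO2H and the ring O–CH2 to the lactone carbonyl.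

Key step: step 7

Remark: the acetal carbon of the oxan-2-yl (THP) group and the oxirane carbon of 10 are carried as mixtures of both configurations. Both centres disappear later (steps 5 and 7), so the SMILES leave them undefined. Ring atoms are numbered as in the lactone: O1, C2 (carbonyl), C3 (methylene-bearing), C4 (carboxyl-bearing), C5 (chain-bearing).

Step 1
Reactants: 1 12-bromododecan-1-ol
Product: 2 2-[(12-bromododecyl)oxy]oxane
Conditions: 3,4-dihydro-2H-pyran (1.3 equiv), PPTS (5 mol %), CH2Cl2, rt
Reagents that add atoms: 3,4-dihydro-2H-pyran, C1=COCCC1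
Why: Acid-catalysed addition of the alcohol to the enol ether (tetrahydropyranylation) masks the hydroxyl as an acetal that is inert to the Grignard, ylide and NaH steps and can later be exchanged for acetate in one operation.

Step 2
Reactants: 2 2-[(12-bromododecyl)oxy]oxane; 3 (R)-epichlorohydrin [(2R)-2-(chloromethyl)oxirane]
Product: 5 (2R)-1-chloro-15-(oxan-2-yloxy)pentadecan-2-ol, via Grignard reagent 4 (not isolated)
Conditions: Mg, THF, 45 °C; then CuI (10 mol %), 3 (1.2 equiv), THF, −40 to −10 °C; aq NH4Cl
Reagents that add atoms: none
Why: Copper-catalysed SN2 opening of the oxirane at its CH2 terminus by the alkyl Grignard reagent (CuI, monovalent copper) leaves the C–Cl bond and the stereocentre untouched, so the (R) centre of 3 becomes the future C5 without change.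

Step 3
Reactants: 5 (2R)-1-chloro-15-(oxan-2-yloxy)pentadecan-2-ol
Product: 7 (3R)-16-(oxan-2-yloxy)hexadec-1-en-3-ol, via oxirane 6 (not isolated)
Conditions: Me3S+ I− (4 equiv), n-BuLi (3.8 equiv), THF, −10 °C; then 5, −10 °C to rt
Reagents that add atoms: trimethylsulfonium iodide, C[S+](C)C.[I-]
Why: Dimethylsulfonium methylide closes the chlorohydrin to oxirane 6, opens it at CH2, and a further equivalent eliminates Me2S from the resulting sulfonium alkoxide, a known one-carbon homologation of terminal epoxides to allylic alcohols that does not touch the carbinol centre.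

Step 4
Reactants: 7 (3R)-16-(oxan-2-yloxy)hexadec-1-en-3-ol
Product: 8 2-{[(14R)-14-(prop-2-yn-1-yloxy)hexadec-15-en-1-yl]oxy}oxane
Conditions: NaH (1.5 equiv), propargyl bromide (1.5 equiv), Bu4NI (5 mol %), THF, 0 °C to rt
Reagents that add atoms: propargyl bromide (3-bromoprop-1-yne), C#CCBr
Why: Williamson etherification of the sodium alkoxide with the reactive propargylic bromide takes place at oxygen, so the configuration of the carbinol carbon is retained.

Step 5
Reactants: 8 2-{[(14R)-14-(prop-2-yn-1-yloxy)hexadec-15-en-1-yl]oxy}oxane
Product: 9 (14R)-14-(prop-2-yn-1-yloxy)hexadec-15-en-1-yl acetate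
Conditions: AcCl (3 equiv), AcOH, 35–40 °C
Reagents that add atoms: acetyl chloride, CC(=O)Cl
Why: Acid-promoted cleavage of the tetrahydropyranyl acetal with in situ acetylation of the freed primary alcohol (the classical AcCl/AcOH exchange of a THP ether for an acetate) should leave the dialkyl ether, the alkene and the alkyne untouched.

Step 6
Reactants: 9 (14R)-14-(prop-2-yn-1-yloxy)hexadec-15-en-1-yl acetate
Product: 10 (14R)-14-(oxiran-2-yl)-14-(prop-2-yn-1-yloxy)tetradecyl acetate (both epimers at the oxirane carbon)
Conditions: mCPBA (2 equiv), NaHCO3, CH2Cl2, rt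
Reagents that add atoms: mCPBA (3-chloroperoxybenzoic acid), OOC(=O)c1cccc(Cl)c1
Why: Prilezhaev epoxidation takes place at the alkene, which reacts far faster with the peracid than the terminal alkyne, and no facial control is needed because the new oxirane carbon becomes a planar radical in step 7.

Step 7
Reactants: 10 (14R)-14-(oxiran-2-yl)-14-(prop-2-yn-1-yloxy)tetradecyl acetate
Product: 13 13-[(2R,3R)-3-(hydroxymethyl)-4-methylideneoxolan-2-yl]tridecyl acetate, via titanoxy alkyl radical 11 (not isolated), via cyclised alkenyl radical 12 (not isolated)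
Conditions: Cp2TiCl2 (2.5 equiv), Zn dust, THF, rt (green Cp2TiCl), added slowly to 10 in THF, rt; then 1 M HCl
Reagents that add atoms: none
Why: Cp2TiCl (trivalent titanium) transfers one electron to the oxirane, which opens at its more substituted C–O bond to the secondary radical 11 at the future C4 carrying the CH2O–Ti group; 11 adds to the internal alkyne carbon to give alkenyl radical 12, which is reduced by a second Cp2TiCl (or takes hydrogen from THF) and protonated on work-up, titanium returning to Cp2TiCl2. The closest known reaction type is the Nugent–RajanBabu titanocene epoxide opening followed by radical cyclization onto an alkyne, an established entry to 3-methylene-4-(hydroxymethyl)oxolanes. The oxolane ring closes in the 5-exo-dig mode through formation of the C3–C4 bond. The new stereocentre C4 is controlled by the C5 carbinol centre: in the envelope-like transition state the CH2O–Ti group on the radical carbon turns away from the C5 alkyl chain, which should give the 4,5-trans (2R,3R) product from both oxirane epimers. The step needs regioselective opening to the secondary radical (secured by radical stability), ring closure faster than capture of 11 as an alkyltitanium that would eliminate (secured by slow addition, which keeps Cp2TiCl dilute) and an untouched acetate (esters are inert to Cp2TiCl).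

Step 8
Reactants: 13 13-[(2R,3R)-3-(hydroxymethyl)-4-methylideneoxolan-2-yl]tridecyl acetate
Product: 15 (2R,3S)-2-[13-(acetyloxy)tridecyl]-4-methylideneoxolane-3-carboxylic acid, via aldehyde 14 (not isolated)
Conditions: CrO3, H2SO4, H2O, acetone, 0 °C; then i-PrOH
Reagents that add atoms: water, O
Why: Jones oxidation through the chromate ester, aldehyde 14 and its hydrate gives the acid rapidly at 0 °C, which should leave the C4 centre, the exocyclic alkene and the acetate intact.

Step 9
Reactants: 15 (2R,3S)-2-[13-(acetyloxy)tridecyl]-4-methylideneoxolane-3-carboxylic acid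
Product: 16 (2R,3S)-2-[13-(acetyloxy)tridecyl]-4-methylidene-5-oxooxolane-3-carboxylic acid (CNP0178400.1)
Conditions: CrO3·2C5H5N (15 equiv, from CrO3 and pyridine), CH2Cl2, rt; dilute HCl work-up
Reagents that add atoms: chromium trioxide, O=[Cr](=O)=O
Why: Allylic oxidation with the CrO3–pyridine complex attacks the ring CH2 that is both allylic and α to the ring oxygen, the known conversion of 3-methyleneoxolanes into α-methylene-γ-butyrolactones, and touches no stereocentre.

Compound list
1 | 12-bromododecan-1-ol | BrCCCCCCCCCCCCO | starting material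
2 | 2-[(12-bromododecyl)oxy]oxane | BrCCCCCCCCCCCCOC1CCCCO1 | intermediate
3 | (R)-epichlorohydrin, (2R)-2-(chloromethyl)oxirane | ClC[C@H]1CO1 | starting material
4 | [12-(oxan-2-yloxy)dodecyl]magnesium bromide | Br[Mg]CCCCCCCCCCCCOC1CCCCO1 | intermediate (not isolated)
5 | (2R)-1-chloro-15-(oxan-2-yloxy)pentadecan-2-ol | ClC[C@H](O)CCCCCCCCCCCCCOC1CCCCO1 | intermediate
6 | (2R)-2-[13-(oxan-2-yloxy)tridecyl]oxirane | C1[C@H](O1)CCCCCCCCCCCCCOC2CCCCO2 | intermediate (not isolated)
7 | (3R)-16-(oxan-2-yloxy)hexadec-1-en-3-ol | C=C[C@H](O)CCCCCCCCCCCCCOC1CCCCO1 | intermediate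
8 | 2-{[(14R)-14-(prop-2-yn-1-yloxy)hexadec-15-en-1-yl]oxy}oxane | C=C[C@H](OCC#C)CCCCCCCCCCCCCOC1CCCCO1 | intermediate
9 | (14R)-14-(prop-2-yn-1-yloxy)hexadec-15-en-1-yl acetate | C=C[C@H](OCC#C)CCCCCCCCCCCCCOC(C)=O | intermediate
10 | (14R)-14-(oxiran-2-yl)-14-(prop-2-yn-1-yloxy)tetradecyl acetate | C#CCO[C@H](CCCCCCCCCCCCCOC(C)=O)C1CO1 | intermediate
11 | secondary carbon radical from opening of 10, as its Cp2Ti(Cl) alkoxide | C#CCO[C@H](CCCCCCCCCCCCCOC(C)=O)[CH]CO[Ti](Cl)(C1C=CC=C1)C1C=CC=C1 | intermediate (not isolated)
12 | cyclised alkenyl radical, as its Cp2Ti(Cl) alkoxide | [CH]=C1CO[C@H](CCCCCCCCCCCCCOC(C)=O)[C@H]1CO[Ti](Cl)(C2C=CC=C2)C2C=CC=C2 | intermediate (not isolated)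
13 | 13-[(2R,3R)-3-(hydroxymethyl)-4-methylideneoxolan-2-yl]tridecyl acetate | C=C1CO[C@H](CCCCCCCCCCCCCOC(C)=O)[C@H]1CO | intermediate
14 | 13-[(2R,3S)-3-formyl-4-methylideneoxolan-2-yl]tridecyl acetate | C=C1CO[C@H](CCCCCCCCCCCCCOC(C)=O)[C@H]1C=O | intermediate (not isolated)
15 | (2R,3S)-2-[13-(acetyloxy)tridecyl]-4-methylideneoxolane-3-carboxylic acid | C=C1CO[C@H](CCCCCCCCCCCCCOC(C)=O)[C@H]1C(=O)O | intermediate
16 | (2R,3S)-2-[13-(acetyloxy)tridecyl]-4-methylidene-5-oxooxolane-3-carboxylic acid | C=C1C(=O)O[C@H](CCCCCCCCCCCCCOC(C)=O)[C@H]1C(=O)O | target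

Total steps: 9. Longest linear sequence: 9 steps, from 1.

Steps most likely to fail

Step 7. Capture of radical 11 by a second Cp2TiCl and β-elimination (deoxygenation to the alkene) may outrun ring closure, and facial control at C4 may be incomplete. The fallback closes the same C3–C4 bond by a palladium-catalysed borylative enyne cyclization instead of a radical process. It sets out from enyne 9 (step 6 is skipped): B2pin2, Pd(OAc)2 (5 mol %), MeOH, toluene, 50 °C should bring about hydropalladation of the alkyne, 5-exo insertion of the vinyl group and transmetalation to give 13-[(2R,3S)-4-methylidene-3-[(4,4,5,5-tetramethyl-1,3,2-dioxaborolan-2-yl)methyl]oxolan-2-yl]tridecyl acetate F1. Oxidation of its C–B bond with NaBO3·4H2O in THF/H2O at rt comes back to the route at alcohol 13.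

Step 9. The C–H oxidation of the free acid may be sluggish, with over-oxidation and migration of the exocyclic double bond into the ring on long exposure to pyridine. The fallback oxygenates the ring CH2 in two mild, chromium-free stages and sets out from acid 15. Allylic hydroxylation with SeO2 (0.5 equiv) and t-BuOOH in CH2Cl2 at rt (ene reaction, then [2,3]-shift at the O–CH2 position) should give the lactol (2R,3S)-2-[13-(acetyloxy)tridecyl]-5-hydroxy-4-methylideneoxolane-3-carboxylic acid F2. Oxidation of the lactol with TEMPO (10 mol %) and PhI(OAc)2 in CH2Cl2 comes back to the route at target 16.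

Step 5. The HCl formed may cleave the allylic propargylic ether or add to the alkyne during the acetal exchange. The fallback separates deprotection from acylation and sets out from 8. Methanolysis with PPTS in MeOH at 45 °C gives (14R)-14-(prop-2-yn-1-yloxy)hexadec-15-en-1-ol F3, and acetylation with Ac2O, pyridine and DMAP (5 mol %) in CH2Cl2 comes back to the route at acetate 9.

Further compounds
F1 | step 7 | 13-[(2R,3S)-4-methylidene-3-[(4,4,5,5-tetramethyl-1,3,2-dioxaborolan-2-yl)methyl]oxolan-2-yl]tridecyl acetate | C=C1CO[C@H](CCCCCCCCCCCCCOC(C)=O)[C@H]1CB2OC(C)(C)C(C)(C)O2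
F2 | step 9 | (2R,3S)-2-[13-(acetyloxy)tridecyl]-5-hydroxy-4-methylideneoxolane-3-carboxylic acid | C=C1C(O)O[C@H](CCCCCCCCCCCCCOC(C)=O)[C@H]1C(=O)O
F3 | step 5 | (14R)-14-(prop-2-yn-1-yloxy)hexadec-15-en-1-ol | C=C[C@H](OCC#C)CCCCCCCCCCCCCO
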